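**Retrosynthetic overview**

1. Target 25 is a quaterphenyl of four phloroglucinol rings A–B–C–D with chlorine on ring C. It is traced back through BBr3 cleavage of all alkyl ethers, desilylation and chlorination of the single ring C C–H (25 ⇐ 24 ⇐ 23 ⇐ 21).
2. Ring C is the only ring that is built, and it is formed last (step 7). Without chlorine its six carbons read C–OH, C–ring B, C–OEt, C–H, C–OSi, C–ring D, which is the pattern a 4-aryl-3-ethoxycyclobutenone (11) and an aryl siloxyalkyne (16) deliver in a cyclobutenone–ynol ether benzannulation.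
3. Cyclobutenone 11 ⇐ (2+2) of ethoxyacetylene with the ketene of biaryl acetic acid 7 ⇐ glyoxylation and Wolff–Kishner reduction of hexamethoxybiphenyl 2 ⇐ Ullmann coupling of iodide 1 (rings A and B bought as arenes).
4. Siloxyalkyne 16 ⇐ oxidation and silylation of the acetylide of alkyne 13 ⇐ Ohira–Bestmann alkynylation of aldehyde 12 (ring D bought as an arene).

Key step: step 7

Remark: the B–C biaryl axis is stereogenic but unspecified in the target, so 21 to 25 are taken as racemic about this axis; cyclobutenone 11 is racemic at C4 and that centre is lost in step 7.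

**Route**

Step 1
Reactants: 1 2-iodo-1,3,5-trimethoxybenzene (two equivalents)
Product: 2 2,2',4,4',6,6'-hexamethoxybiphenyl
Conditions: activated Cu bronze, neat, 230 °C, Ar
Reagents that add atoms: none
Why: Ullmann homocoupling of an aryl iodide on copper tolerates the two ortho methoxy groups, and the symmetric product needs no regiocontrol.

Step 2
Reactants: 2 2,2',4,4',6,6'-hexamethoxybiphenyl (2 equiv); 3 ethyl chlorooxoacetate (1 equiv)
Product: 4 ethyl 2-(2,2',4,4',6,6'-hexamethoxybiphenyl-3-yl)-2-oxoacetate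
Conditions: SnCl4, CH2Cl2, −20 to 0 °C; aq. NaHCO3; unreacted 2 recovered
Reagents that add atoms: none
Why: Friedel–Crafts acylation at one of the four equivalent C–H positions flanked by two methoxy groups should stop largely at the mono stage, because the keto ester deactivates its own ring and the excess of 2 disfavours acylation of the other ring.

Step 3
Reactants: 4 ethyl 2-(2,2',4,4',6,6'-hexamethoxybiphenyl-3-yl)-2-oxoacetate
Product: 7 2-(2,2',4,4',6,6'-hexamethoxybiphenyl-3-yl)acetic acid, via keto acid potassium salt 5 (not isolated), via hydrazone potassium salt 6 (not isolated)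
Conditions: KOH, diethylene glycol/H2O, 80 °C; N2H4·H2O, 130 °C, then 195 °C with removal of water; aq. HCl
Reagents that add atoms: potassium hydroxide, [K+].[OH-]
Why: Saponification followed by Wolff–Kishner reduction (Huang–Minlon modification) of the aryl keto group through its hydrazone should give the arylacetic acid directly, since aryl methyl ethers withstand hot hydroxide.

Step 4
Reactants: 7 2-(2,2',4,4',6,6'-hexamethoxybiphenyl-3-yl)acetic acid; 8 ethoxyacetylene (5 equiv)
Product: 11 3-ethoxy-4-(2,2',4,4',6,6'-hexamethoxybiphenyl-3-yl)cyclobut-2-en-1-one (racemic), via acid chloride 9 (not isolated), via arylketene 10 (not isolated)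
Conditions: 1-chloro-N,N,2-trimethylprop-1-en-1-amine, CH2Cl2, 0 °C to rt; then 8, NEt3 (slow addition), CH2Cl2, 0 °C to rt; chromatography on NEt3-deactivated silica
Reagents that add atoms: none
Why: The chloroenamine forms the acid chloride under neutral conditions that spare the electron-rich rings, NEt3 then gives the arylketene, whose dimerization is slowed by the two ortho methoxy groups, and a ketene–ynol ether (2+2) cycloaddition joins the nucleophilic CH carbon of ethoxyacetylene to the ketene carbonyl carbon to give the 3-ethoxy-4-aryl isomer.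

Step 5
Reactants: 12 2,4,6-trimethoxybenzaldehyde
Product: 13 2-ethynyl-1,3,5-trimethoxybenzene
Conditions: dimethyl (1-diazo-2-oxopropyl)phosphonate, K2CO3, MeOH, 0 °C to rt
Reagents that add atoms: dimethyl (1-diazo-2-oxopropyl)phosphonate, CC(=O)C(=[N+]=[N-])P(=O)(OC)OC
Why: Ohira–Bestmann (Seyferth–Gilbert) homologation converts an aryl aldehyde without α-hydrogens into the terminal alkyne through a diazoalkene and 1,2-shift in the derived alkylidene carbene.

Step 6
Reactants: 13 2-ethynyl-1,3,5-trimethoxybenzene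
Product: 16 triisopropyl[(2,4,6-trimethoxyphenyl)ethynyloxy]silane, via lithium acetylide 14 (not isolated), via lithium ynolate 15 (not isolated)
Conditions: n-BuLi, THF, −78 °C; LiOOC(CH3)3 (from t-BuOOH and LiN(SiMe3)2, THF, −78 °C), −78 to 0 °C; TIPSOTf, −78 to 0 °C
Reagents that add atoms: tert-butyl hydroperoxide, CC(C)(C)OO; triisopropylsilyl trifluoromethanesulfonate, CC(C)[Si](OS(=O)(=O)C(F)(F)F)(C(C)C)C(C)C
Why: Oxidation of a lithium acetylide by the electrophilic oxygen of lithium tert-butyl peroxide is an established route to ynolates, and the hard silyl triflate should silylate the ynolate on oxygen to give the isolable triisopropylsilyl ynol ether.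

Step 7
Reactants: 11 3-ethoxy-4-(2,2',4,4',6,6'-hexamethoxybiphenyl-3-yl)cyclobut-2-en-1-one; 16 triisopropyl[(2,4,6-trimethoxyphenyl)ethynyloxy]silane (1.5 equiv)
Product: 21 5-ethoxy-6-(2,2',4,4',6,6'-hexamethoxybiphenyl-3-yl)-2-(2,4,6-trimethoxyphenyl)-3-(triisopropylsilyloxy)phenol, via vinylketene 17 (not isolated), via vinylcyclobutenone 18 (not isolated), via dienylketene 19 (not isolated), via cyclohexadienone 20 (not isolated)
Conditions: toluene (degassed), 80 °C then 110 °C, sealed tube, Ar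
Reagents that add atoms: none
Why: Heating opens cyclobutenone 11 by 4-electron electrocyclic cleavage of its C1–C4 bond to the aryl(ethoxy)vinylketene 17, whose ketene C=C bond adds the siloxyalkyne in a (2+2) cycloaddition, the nucleophilic aryl-bearing alkyne carbon bonding to the ketene carbonyl carbon and the siloxy carbon to the ketene CH carbon to give 18. Cyclobutenone 18 opens to dienylketene 19, which closes ring C by thermal 6-electron electrocyclization (ketene carbon onto the ring B-bearing terminus) to dienone 20, and tautomerization gives phenol 21. This is the Danheiser benzannulation in its siloxyalkyne form, applied here to a 3-alkoxy-4-arylcyclobutenone. No stereocentre is created, and the B–C axis forms as a racemate. The regiochemistry needed rests on the polarization of the siloxyalkyne, which places ring D beside the new hydroxyl and the siloxy group meta to it. The chemoselectivity needed rests on ring B: both positions ortho to the four-membered ring carry methoxy groups, so closure of 17 onto the aryl ring cannot aromatize, and the doubly flanked hydroxyl of 21 resists acylation by remaining ketene.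

Step 8
Reactants: 21 5-ethoxy-6-(2,2',4,4',6,6'-hexamethoxybiphenyl-3-yl)-2-(2,4,6-trimethoxyphenyl)-3-(triisopropylsilyloxy)phenol
Product: 23 4-chloro-5-ethoxy-6-(2,2',4,4',6,6'-hexamethoxybiphenyl-3-yl)-2-(2,4,6-trimethoxyphenyl)-3-(triisopropylsilyloxy)phenol, via sodium phenoxide 22 (not isolated)
Conditions: NaH, THF, 0 °C; NCS (1.0 equiv), −78 to 0 °C; aq. NH4Cl
Reagents that add atoms: N-chlorosuccinimide, O=C1CCC(=O)N1Cl
Why: In this electrophilic aromatic chlorination the phenoxide is far more nucleophilic than the neutral methoxylated rings A, B and D, and both of its ortho carbons carry aryl groups, so chlorine should enter at the only C–H of ring C, para to the oxide.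

Step 9
Reactants: 23 4-chloro-5-ethoxy-6-(2,2',4,4',6,6'-hexamethoxybiphenyl-3-yl)-2-(2,4,6-trimethoxyphenyl)-3-(triisopropylsilyloxy)phenol
Product: 24 4-chloro-5-ethoxy-6-(2,2',4,4',6,6'-hexamethoxybiphenyl-3-yl)-2-(2,4,6-trimethoxyphenyl)benzene-1,3-diol
Conditions: TBAF, THF, 0 °C, Ar; aq. NH4Cl
Reagents that add atoms: none
Why: Fluoride cleaves the aryl silyl ether through formation of the strong Si–F bond, which secures removal of the silyl group before the boron-mediated ether cleavage, where its loss would be uncertain.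

Step 10
Reactants: 24 4-chloro-5-ethoxy-6-(2,2',4,4',6,6'-hexamethoxybiphenyl-3-yl)-2-(2,4,6-trimethoxyphenyl)benzene-1,3-diol
Product: 25 2-chloro-4-(2,2',4,4',6,6'-hexahydroxybiphenyl-3-yl)-6-(2,4,6-trihydroxyphenyl)benzene-1,3,5-triol (target)
Conditions: BBr3 (large excess), CH2Cl2, −78 °C to rt, Ar; MeOH then H2O at 0 °C; work-up and purification with exclusion of air
Reagents that add atoms: none
Why: Lewis acid ether cleavage with BBr3 (bromide attack on the O-alkyl carbon of the boron-complexed ether) should remove the nine methyl groups and the ethyl group at or below room temperature, conditions under which the aryl chloride and the biaryl bonds are inert.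

**Compound list**

1 | 2-iodo-1,3,5-trimethoxybenzene | COc1cc(OC)c(I)c(OC)c1 | starting material
2 | 2,2',4,4',6,6'-hexamethoxybiphenyl | COc1cc(OC)c(-c2c(OC)cc(OC)cc2OC)c(OC)c1 | intermediate
3 | ethyl chlorooxoacetate | CCOC(=O)C(Cl)=O | starting material
4 | ethyl 2-(2,2',4,4',6,6'-hexamethoxybiphenyl-3-yl)-2-oxoacetate | CCOC(=O)C(=O)c1c(OC)cc(OC)c(-c2c(OC)cc(OC)cc2OC)c1OC | intermediate
5 | potassium 2-(2,2',4,4',6,6'-hexamethoxybiphenyl-3-yl)-2-oxoacetate (not isolated) | [K+].[O-]C(=O)C(=O)c1c(OC)cc(OC)c(-c2c(OC)cc(OC)cc2OC)c1OC | intermediate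
6 | potassium 2-hydrazinylidene-2-(2,2',4,4',6,6'-hexamethoxybiphenyl-3-yl)acetate (not isolated) | [K+].NN=C(C(=O)[O-])c1c(OC)cc(OC)c(-c2c(OC)cc(OC)cc2OC)c1OC | intermediate
7 | 2-(2,2',4,4',6,6'-hexamethoxybiphenyl-3-yl)acetic acid | OC(=O)Cc1c(OC)cc(OC)c(-c2c(OC)cc(OC)cc2OC)c1OC | intermediate
8 | ethoxyacetylene | CCOC#C | starting material
9 | 2-(2,2',4,4',6,6'-hexamethoxybiphenyl-3-yl)acetyl chloride (not isolated) | ClC(=O)Cc1c(OC)cc(OC)c(-c2c(OC)cc(OC)cc2OC)c1OC | intermediate
10 | (2,2',4,4',6,6'-hexamethoxybiphenyl-3-yl)ketene (not isolated) | O=C=Cc1c(OC)cc(OC)c(-c2c(OC)cc(OC)cc2OC)c1OC | intermediate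
11 | 3-ethoxy-4-(2,2',4,4',6,6'-hexamethoxybiphenyl-3-yl)cyclobut-2-en-1-one (racemic) | CCOC1=CC(=O)C1c1c(OC)cc(OC)c(-c2c(OC)cc(OC)cc2OC)c1OC | intermediate
12 | 2,4,6-trimethoxybenzaldehyde | COc1cc(OC)c(C=O)c(OC)c1 | starting material
13 | 2-ethynyl-1,3,5-trimethoxybenzene | COc1cc(OC)c(C#C)c(OC)c1 | intermediate
14 | lithium (2,4,6-trimethoxyphenyl)acetylide (not isolated) | [Li+].[C-]#Cc1c(OC)cc(OC)cc1OC | intermediate
15 | lithium 2-(2,4,6-trimethoxyphenyl)ethynolate (not isolated) | [Li+].[O-]C#Cc1c(OC)cc(OC)cc1OC | intermediate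
16 | triisopropyl[(2,4,6-trimethoxyphenyl)ethynyloxy]silane | COc1cc(OC)c(C#CO[Si](C(C)C)(C(C)C)C(C)C)c(OC)c1 | intermediate
17 | (3Z)-3-ethoxy-4-(2,2',4,4',6,6'-hexamethoxybiphenyl-3-yl)buta-1,3-dien-1-one, aryl trans to the ketene CH carbon (not isolated) | O=C=C/C(OCC)=C/c1c(OC)cc(OC)c(-c2c(OC)cc(OC)cc2OC)c1OC | intermediate
18 | 4-[(Z)-1-ethoxy-2-(2,2',4,4',6,6'-hexamethoxybiphenyl-3-yl)ethenyl]-2-(2,4,6-trimethoxyphenyl)-3-(triisopropylsilyloxy)cyclobut-2-en-1-one (racemic, not isolated) | O=C1C(c2c(OC)cc(OC)cc2OC)=C(O[Si](C(C)C)(C(C)C)C(C)C)C1/C(OCC)=C/c1c(OC)cc(OC)c(-c2c(OC)cc(OC)cc2OC)c1OC | intermediate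
19 | 5-ethoxy-6-(2,2',4,4',6,6'-hexamethoxybiphenyl-3-yl)-2-(2,4,6-trimethoxyphenyl)-3-(triisopropylsilyloxy)hexa-1,3,5-trien-1-one, C2 and C5 cis across the 3,4-double bond, C4 and aryl trans across the 5,6-double bond (not isolated) | O=C=C(c1c(OC)cc(OC)cc1OC)/C(O[Si](C(C)C)(C(C)C)C(C)C)=C\C(OCC)=C\c1c(OC)cc(OC)c(-c2c(OC)cc(OC)cc2OC)c1OC | intermediate
20 | 5-ethoxy-6-(2,2',4,4',6,6'-hexamethoxybiphenyl-3-yl)-2-(2,4,6-trimethoxyphenyl)-3-(triisopropylsilyloxy)cyclohexa-2,4-dien-1-one (not isolated) | O=C1C(c2c(OC)cc(OC)cc2OC)=C(O[Si](C(C)C)(C(C)C)C(C)C)C=C(OCC)C1c1c(OC)cc(OC)c(-c2c(OC)cc(OC)cc2OC)c1OC | intermediate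
21 | 5-ethoxy-6-(2,2',4,4',6,6'-hexamethoxybiphenyl-3-yl)-2-(2,4,6-trimethoxyphenyl)-3-(triisopropylsilyloxy)phenol | COc1cc(OC)c(-c2c(O)c(-c3c(OC)cc(OC)c(-c4c(OC)cc(OC)cc4OC)c3OC)c(OCC)cc2O[Si](C(C)C)(C(C)C)C(C)C)c(OC)c1 | intermediate
22 | sodium phenoxide of 21 (not isolated) | COc1cc(OC)c(-c2c([O-])c(-c3c(OC)cc(OC)c(-c4c(OC)cc(OC)cc4OC)c3OC)c(OCC)cc2O[Si](C(C)C)(C(C)C)C(C)C)c(OC)c1.[Na+] | intermediate
23 | 4-chloro-5-ethoxy-6-(2,2',4,4',6,6'-hexamethoxybiphenyl-3-yl)-2-(2,4,6-trimethoxyphenyl)-3-(triisopropylsilyloxy)phenol | COc1cc(OC)c(-c2c(O)c(-c3c(OC)cc(OC)c(-c4c(OC)cc(OC)cc4OC)c3OC)c(OCC)c(Cl)c2O[Si](C(C)C)(C(C)C)C(C)C)c(OC)c1 | intermediate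
24 | 4-chloro-5-ethoxy-6-(2,2',4,4',6,6'-hexamethoxybiphenyl-3-yl)-2-(2,4,6-trimethoxyphenyl)benzene-1,3-diol | COc1cc(OC)c(-c2c(O)c(-c3c(OC)cc(OC)c(-c4c(OC)cc(OC)cc4OC)c3OC)c(OCC)c(Cl)c2O)c(OC)c1 | intermediate
25 | 2-chloro-4-(2,2',4,4',6,6'-hexahydroxybiphenyl-3-yl)-6-(2,4,6-trihydroxyphenyl)benzene-1,3,5-triol | Oc1cc(O)c(-c2c(O)cc(O)c(-c3c(O)c(Cl)c(O)c(-c4c(O)cc(O)cc4O)c3O)c2O)c(O)c1 | target

**Step count**

Total steps: 10. Longest linear sequence: 8 steps (1, 2, 3, 4, 7, 8, 9, 10); steps 5 and 6 form the second branch.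

**Steps most likely to fail**

Step 7. Capture of vinylketene 17 by the di-ortho-substituted aryl siloxyalkyne may be slower than oligomerization of the ketene or thermal decay of 16, or adduct 18 may stall before its ring opening. In the fallback the two heteroatom-substituted alkynes exchange roles. It sets out from acid 7 and siloxyalkyne 16 and comes back at target 25. Ketene 10, generated from 7 through chloride 9 as in step 4, is trapped at room temperature by 16 in a (2+2) cycloaddition to give 4-(2,2',4,4',6,6'-hexamethoxybiphenyl-3-yl)-2-(2,4,6-trimethoxyphenyl)-3-(triisopropylsilyloxy)cyclobut-2-en-1-one F1. Heating F1 in toluene (80 to 110 °C) with an excess of the small ethoxyacetylene 8 is a benzannulation of the same type with an alkoxyacetylene. It should give 3-ethoxy-6-(2,2',4,4',6,6'-hexamethoxybiphenyl-3-yl)-4-(2,4,6-trimethoxyphenyl)-5-(triisopropylsilyloxy)phenol F2, whose only ring C C–H is ortho to the free hydroxyl. Chlorination of its sodium phenoxide with NCS gives 2-chloro-3-ethoxy-6-(2,2',4,4',6,6'-hexamethoxybiphenyl-3-yl)-4-(2,4,6-trimethoxyphenyl)-5-(triisopropylsilyloxy)phenol F3. TBAF then gives 4-chloro-5-ethoxy-2-(2,2',4,4',6,6'-hexamethoxybiphenyl-3-yl)-6-(2,4,6-trimethoxyphenyl)benzene-1,3-diol F4, a regioisomer of 24 in the position of the ethyl group only. BBr3 cleavage of F4 returns to the route at 25.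

Step 4. Amine-promoted dimerization of the arylketene, or addition of hydrogen chloride from the ammonium salt to ethoxyacetylene, may outrun the cycloaddition, and the acid-sensitive vinylogous ester may hydrolyse on isolation. The fallback generates the ketene without amine by a Wolff rearrangement. It sets out from biaryl 2 and comes back at cyclobutenone 11. Friedel–Crafts acetylation (acetyl chloride, SnCl4, CH2Cl2, −20 °C, 2 in excess) gives 1-(2,2',4,4',6,6'-hexamethoxybiphenyl-3-yl)ethanone F5. Its lithium enolate (LiN(SiMe3)2, THF, −78 °C) is acylated with 2,2,2-trifluoroethyl trifluoroacetate to 4,4,4-trifluoro-1-(2,2',4,4',6,6'-hexamethoxybiphenyl-3-yl)butane-1,3-dione F6, used crude. Diazo transfer from methanesulfonyl azide (NEt3, H2O, MeCN) with loss of the trifluoroacetyl group gives 2-diazo-1-(2,2',4,4',6,6'-hexamethoxybiphenyl-3-yl)ethanone F7. Irradiation of F7 (300 nm, CH2Cl2, room temperature) in the presence of 8 triggers Wolff rearrangement with aryl migration to ketene 10 under neutral conditions, and its (2+2) cycloaddition with 8 returns to the route at 11.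

Step 8. Electrophilic chlorine may be consumed by the methoxylated rings A, B and D, or attack at the para carbon next to the bulky silyl ether may be slow enough for dearomatizing chlorination at an aryl-bearing carbon to intervene. The fallback changes the order of events and the selectivity principle. It sets out from 21 and comes back at 24. Desilylation with TBAF first gives 5-ethoxy-4-(2,2',4,4',6,6'-hexamethoxybiphenyl-3-yl)-2-(2,4,6-trimethoxyphenyl)benzene-1,3-diol F8, in which the ring C C–H is ortho to a free hydroxyl. Hydroxyl-directed ortho-chlorination follows, with SO2Cl2 and a catalytic secondary amine (2,2,6,6-tetramethylpiperidine, toluene, 0 °C). The N-chloroammonium species is held by hydrogen bonding to the phenol and delivers chlorine to the adjacent carbon and not to the methoxylated rings, which returns to the route at 24.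

**Further compounds**

F1 | step 7 | 4-(2,2',4,4',6,6'-hexamethoxybiphenyl-3-yl)-2-(2,4,6-trimethoxyphenyl)-3-(triisopropylsilyloxy)cyclobut-2-en-1-one | O=C1C(c2c(OC)cc(OC)cc2OC)=C(O[Si](C(C)C)(C(C)C)C(C)C)C1c1c(OC)cc(OC)c(-c2c(OC)cc(OC)cc2OC)c1OC
F2 | step 7 | 3-ethoxy-6-(2,2',4,4',6,6'-hexamethoxybiphenyl-3-yl)-4-(2,4,6-trimethoxyphenyl)-5-(triisopropylsilyloxy)phenol | CCOc1cc(O)c(-c2c(OC)cc(OC)c(-c3c(OC)cc(OC)cc3OC)c2OC)c(O[Si](C(C)C)(C(C)C)C(C)C)c1-c1c(OC)cc(OC)cc1OC
F3 | step 7 | 2-chloro-3-ethoxy-6-(2,2',4,4',6,6'-hexamethoxybiphenyl-3-yl)-4-(2,4,6-trimethoxyphenyl)-5-(triisopropylsilyloxy)phenol | CCOc1c(Cl)c(O)c(-c2c(OC)cc(OC)c(-c3c(OC)cc(OC)cc3OC)c2OC)c(O[Si](C(C)C)(C(C)C)C(C)C)c1-c1c(OC)cc(OC)cc1OC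
F4 | step 7 | 4-chloro-5-ethoxy-2-(2,2',4,4',6,6'-hexamethoxybiphenyl-3-yl)-6-(2,4,6-trimethoxyphenyl)benzene-1,3-diol | CCOc1c(Cl)c(O)c(-c2c(OC)cc(OC)c(-c3c(OC)cc(OC)cc3OC)c2OC)c(O)c1-c1c(OC)cc(OC)cc1OC
F5 | step 4 | 1-(2,2',4,4',6,6'-hexamethoxybiphenyl-3-yl)ethanone | CC(=O)c1c(OC)cc(OC)c(-c2c(OC)cc(OC)cc2OC)c1OC
F6 | step 4 | 4,4,4-trifluoro-1-(2,2',4,4',6,6'-hexamethoxybiphenyl-3-yl)butane-1,3-dione | O=C(CC(=O)C(F)(F)F)c1c(OC)cc(OC)c(-c2c(OC)cc(OC)cc2OC)c1OC
F7 | step 4 | 2-diazo-1-(2,2',4,4',6,6'-hexamethoxybiphenyl-3-yl)ethanone | [N-]=[N+]=CC(=O)c1c(OC)cc(OC)c(-c2c(OC)cc(OC)cc2OC)c1OC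
F8 | step 8 | 5-ethoxy-4-(2,2',4,4',6,6'-hexamethoxybiphenyl-3-yl)-2-(2,4,6-trimethoxyphenyl)benzene-1,3-diol | COc1cc(OC)c(-c2c(O)c(-c3c(OC)cc(OC)c(-c4c(OC)cc(OC)cc4OC)c3OC)c(OCC)cc2O)c(OC)c1
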